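Ring A, the hydroxylated ε-ring, is cut across C2–C3 and C5–C6 (carotenoid numbering). The cut exploits that C2 and C6 flank the quaternary C1 and can both be ester enolate carbons: C2–C1(CH3)2–C6 with C7 is dimethyl 3,3-dimethylglutarate, and C3–C4=C5(CH3) is methyl but-2-ynoate, whose ester and alkyne carbons already carry the C3 oxygen, the C4=C5 alkene and the C5 methyl group. One Michael–Dieckmann [3+3] annulation of the glutarate bis-enolate with the ynoate forms both bonds. The surplus ester is then removed, C3 and C6 are fixed by a catalyst-controlled reduction with kinetic resolution, and the ring enters a C15 + C10 + C15 Wittig assembly.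

Key step: step 1

Assumption: (S)-(−)-α-ionone 13 is taken as a purchasable single enantiomer (otherwise it is separated from cheap racemic α-ionone by preparative chromatography on a chiral phase). Ring atoms carry carotenoid numbers (C1 = C(CH3)2, C3 = carbinol carbon, C6 = ring CH bearing the chain, primes for ring B).

Step 1
Reactants: 1 dimethyl 3,3-dimethylpentanedioate; 2 methyl but-2-ynoate
Product: 5 dimethyl 2,2,4-trimethyl-6-oxocyclohex-4-ene-1,3-dicarboxylate (racemic; epimers and enol forms), via dilithium bis-enolate 3 (not isolated), via acyclic Michael adduct enolate 4 (not isolated)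
Conditions: LiN(iPr)2 (2.2 equiv), THF, −78 °C; then 2 (1.0 equiv) added slowly to dilute 3; −78 to 25 °C; 1 M HCl
Reagents that add atoms: none
Why: One enolate carbon of the symmetric bis-enolate adds in conjugate fashion to the β-carbon of the ynoate (C5–C6 bond) and, after proton transfer to C4 of the allenolate, the second enolate acylates the ynoate-derived ester with loss of methoxide (C2–C3 bond), the cyclic β-keto ester enolate being the thermodynamic sink. This is a tandem Michael–Dieckmann (Michael–Claisen) [3+3] annulation, the known route from ester or ketone enolates and unsaturated or acetylenic esters to cyclohexenone and cyclohexane-1,3-dione carboxylates. Ring A closes in the Dieckmann event, a 6-(enolexo)-exo-trig acylation; should acylation come first, the closure is a 6-endo-dig Michael addition and the same ring results because the bis-enolate is symmetric. The two ring CH(CO2CH3) centres (C2 and C6) form without control and are epimerisable; C2 loses its ester in step 2 and C6 is selected in step 3. The step needs a 1:1 union and acylation only at the ynoate carbonyl: both glutarate esters stay masked as enolates, so the only electrophilic acyl group is that of 2, and slow addition of 2 to dilute 3 should curb double Michael addition. The alkyne oxidation level places the C4=C5 double bond next to the C5 methyl group without a later elimination.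

Step 2
Reactants: 5 dimethyl 2,2,4-trimethyl-6-oxocyclohex-4-ene-1,3-dicarboxylate
Product: 6 methyl 2,6,6-trimethyl-4-oxocyclohex-2-ene-1-carboxylate (racemic)
Conditions: LiCl (1.2 equiv), H2O (2 equiv), DMSO, 140 °C
Reagents that add atoms: none
Why: Krapcho dealkoxycarbonylation, in which chloride demethylates and the β-keto carboxylate at C2 loses CO2 readily, whereas the ester on C6 is only vinylogously activated and should survive; the C2 stereocentre disappears and C6 stays racemic.

Step 3
Reactants: 6 methyl 2,6,6-trimethyl-4-oxocyclohex-2-ene-1-carboxylate (racemic)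
Product: 7 methyl (1S,4S)-4-hydroxy-2,6,6-trimethylcyclohex-2-ene-1-carboxylate
Conditions: (R)-2-methyl-CBS-oxazaborolidine [(R)-1-methyl-3,3-diphenyltetrahydro-1H,3H-pyrrolo[1,2-c][1,3,2]oxazaborole, C18H20BNO] (0.2 equiv), catecholborane (0.6 equiv), toluene, −78 °C, run to about half conversion; MeOH quench
Reagents that add atoms: none
Why: CBS reduction run as a kinetic resolution: the (R)-catalyst, with the alkenyl flank as the large group, delivers hydride to the face of C3 that gives the (3S)-alcohol, and only in the (6S)-enantiomer of 6 is this also the face anti to the pseudoaxial C1 methyl group (syn to the pseudoaxial ester), so that enantiomer should be reduced preferentially to the 3,6-trans alcohol 7 while (6R)-6 is left behind and can be racemised with base and recycled.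

Step 4
Reactants: 7 methyl (1S,4S)-4-hydroxy-2,6,6-trimethylcyclohex-2-ene-1-carboxylate
Product: 8 methyl (1S,4S)-4-[(tert-butyldimethylsilyl)oxy]-2,6,6-trimethylcyclohex-2-ene-1-carboxylate
Conditions: tBuMe2SiCl, imidazole, DMF, 25 °C
Reagents that add atoms: tert-butyldimethylsilyl chloride CC(C)(C)[Si](C)(C)Cl
Why: Silyl ether protection of the secondary allylic alcohol shields it in the hydride reduction and, later, from ionisation in the acidic salt-forming step.

Step 5
Reactants: 8 methyl (1S,4S)-4-[(tert-butyldimethylsilyl)oxy]-2,6,6-trimethylcyclohex-2-ene-1-carboxylate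
Product: 9 (1S,4S)-4-[(tert-butyldimethylsilyl)oxy]-2,6,6-trimethylcyclohex-2-ene-1-carbaldehyde
Conditions: iBu2AlH (1.1 equiv), CH2Cl2, −78 °C; aq. potassium sodium tartrate
Reagents that add atoms: none
Why: Partial ester reduction with DIBAL-H, in which the tetrahedral aluminium hemiacetal of this hindered ester should persist at −78 °C and release the aldehyde on neutral work-up without touching the C6 centre.

Step 6
Reactants: 9 (1S,4S)-4-[(tert-butyldimethylsilyl)oxy]-2,6,6-trimethylcyclohex-2-ene-1-carbaldehyde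
Product: 10 (3E)-4-[(1S,4S)-4-[(tert-butyldimethylsilyl)oxy]-2,6,6-trimethylcyclohex-2-en-1-yl]but-3-en-2-one
Conditions: Ph3P=CHC(O)CH3 (1.5 equiv), toluene, 90 °C
Reagents that add atoms: 1-(triphenylphosphoranylidene)propan-2-one CC(=O)C=P(c1ccccc1)(c1ccccc1)c1ccccc1
Why: Wittig olefination with a stabilised ylide should give the (E)-enone (C7=C8) under neutral conditions that leave the enolisable C6 centre and the deconjugated C4=C5 alkene untouched.

Step 7
Reactants: 10 (3E)-4-[(1S,4S)-4-[(tert-butyldimethylsilyl)oxy]-2,6,6-trimethylcyclohex-2-en-1-yl]but-3-en-2-one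
Product: 11 (1E)-1-[(1S,4S)-4-[(tert-butyldimethylsilyl)oxy]-2,6,6-trimethylcyclohex-2-en-1-yl]-3-methylpenta-1,4-dien-3-ol (both epimers at the new carbinol carbon)
Conditions: CH2=CHMgBr (1.5 equiv), THF, −20 to 0 °C; aq. NH4Cl
Reagents that add atoms: vinylmagnesium bromide C=C[Mg]Br
Why: 1,2-Grignard addition to the enone (the vinyl-ionol reaction); the new carbinol centre forms without control and is destroyed in step 8.

Step 8
Reactants: 11 (1E)-1-[(1S,4S)-4-[(tert-butyldimethylsilyl)oxy]-2,6,6-trimethylcyclohex-2-en-1-yl]-3-methylpenta-1,4-dien-3-ol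
Product: 12 [(2E,4E)-5-[(1S,4S)-4-[(tert-butyldimethylsilyl)oxy]-2,6,6-trimethylcyclohex-2-en-1-yl]-3-methylpenta-2,4-dien-1-yl]triphenylphosphonium bromide
Conditions: Ph3P·HBr (1.05 equiv), CH2Cl2, 0 to 25 °C
Reagents that add atoms: triphenylphosphine hydrobromide [Br-].[PH+](c1ccccc1)(c1ccccc1)c1ccccc1
Why: Phosphonium salt formation by ionisation of the tertiary doubly allylic alcohol and capture of the pentadienyl cation by PPh3 at its primary terminus, giving mainly the (9E)-salt; this weak acid should not ionise the ring silyl ether.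

Step 9
Reactants: 13 (S)-α-ionone, (3E)-4-[(1S)-2,6,6-trimethylcyclohex-2-en-1-yl]but-3-en-2-one
Product: 14 (1E)-3-methyl-1-[(1S)-2,6,6-trimethylcyclohex-2-en-1-yl]penta-1,4-dien-3-ol (both epimers at the carbinol carbon)
Conditions: CH2=CHMgBr (1.5 equiv), THF, −20 to 0 °C; aq. NH4Cl
Reagents that add atoms: vinylmagnesium bromide C=C[Mg]Br
Why: 1,2-Grignard addition to the enone; C6′ is not involved and the new carbinol centre is lost in step 10.

Step 10
Reactants: 14 (1E)-3-methyl-1-[(1S)-2,6,6-trimethylcyclohex-2-en-1-yl]penta-1,4-dien-3-ol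
Product: 15 [(2E,4E)-3-methyl-5-[(1S)-2,6,6-trimethylcyclohex-2-en-1-yl]penta-2,4-dien-1-yl]triphenylphosphonium bromide
Conditions: Ph3P·HBr, MeOH, 25 °C
Reagents that add atoms: triphenylphosphine hydrobromide [Br-].[PH+](c1ccccc1)(c1ccccc1)c1ccccc1
Why: Phosphonium salt formation with allylic transposition, the standard entry to C15 Wittig salts of ionones, which leaves C6′ unchanged.

Step 11
Reactants: 15 [(2E,4E)-3-methyl-5-[(1S)-2,6,6-trimethylcyclohex-2-en-1-yl]penta-2,4-dien-1-yl]triphenylphosphonium bromide; 16 (2E,4E,6E)-2,7-dimethylocta-2,4,6-trienedial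
Product: 18 (6S)-12′-apo-ε-caroten-12′-al [(2E,4E,6E,8E,10E,12E)-2,7,11-trimethyl-13-[(1S)-2,6,6-trimethylcyclohex-2-en-1-yl]trideca-2,4,6,8,10,12-hexaenal], via ylide 17 (not isolated)
Conditions: NaOMe, MeOH/CH2Cl2, 0 to 25 °C, 15 added to excess 16 (2.5 equiv); then heptane, 80 °C
Reagents that add atoms: none
Why: Wittig olefination in which excess dialdehyde and the lower reactivity of the more conjugated product aldehyde should favour mono-condensation, and heating equilibrates the hindered (Z)-isomer of the new disubstituted double bond to (E).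

Step 12
Reactants: 18 (6S)-12′-apo-ε-caroten-12′-al; 12 [(2E,4E)-5-[(1S,4S)-4-[(tert-butyldimethylsilyl)oxy]-2,6,6-trimethylcyclohex-2-en-1-yl]-3-methylpenta-2,4-dien-1-yl]triphenylphosphonium bromide
Product: 20 (3S,6S,6′S)-3-[(tert-butyldimethylsilyl)oxy]-ε,ε-carotene, via ylide 19 (not isolated)
Conditions: NaOMe, MeOH/CH2Cl2, 25 °C; then heptane, 80 °C
Reagents that add atoms: none
Why: Wittig olefination forming C11=C12, followed by thermal Z/E equilibration to the all-E polyene; neither ring stereocentre is affected under these basic, non-acidic conditions.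

Step 13
Reactants: 20 (3S,6S,6′S)-3-[(tert-butyldimethylsilyl)oxy]-ε,ε-carotene
Product: 21 (3S,6S,6′S)-ε,ε-caroten-3-ol (CNP0153224.1)
Conditions: Bu4NF, THF, 0 to 25 °C
Reagents that add atoms: none
Why: Fluoride-mediated desilylation frees the allylic alcohol under non-acidic conditions, which avoids ionisation and epimerisation at C3.

Compound list
1 | dimethyl 3,3-dimethylpentanedioate (dimethyl 3,3-dimethylglutarate) | COC(=O)CC(C)(C)CC(=O)OC | starting material
2 | methyl but-2-ynoate | CC#CC(=O)OC | starting material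
3 | dilithium bis-enolate of 1 | COC(O[Li])=CC(C)(C)C=C(OC)O[Li] | intermediate
4 | lithium enolate of dimethyl (2Z)-4-(methoxycarbonyl)-3,5,5-trimethylhept-2-enedioate (acyclic Michael adduct) | COC(=O)/C=C(/C)C(C(=O)OC)C(C)(C)C=C(OC)O[Li] | intermediate
5 | dimethyl 2,2,4-trimethyl-6-oxocyclohex-4-ene-1,3-dicarboxylate (racemic; epimers and enol forms) | COC(=O)C1C(=O)C=C(C)C(C(=O)OC)C1(C)C | intermediate
6 | methyl 2,6,6-trimethyl-4-oxocyclohex-2-ene-1-carboxylate (racemic) | COC(=O)C1C(C)=CC(=O)CC1(C)C | intermediate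
7 | methyl (1S,4S)-4-hydroxy-2,6,6-trimethylcyclohex-2-ene-1-carboxylate | COC(=O)[C@@H]1C(C)=C[C@@H](O)CC1(C)C | intermediate
8 | methyl (1S,4S)-4-[(tert-butyldimethylsilyl)oxy]-2,6,6-trimethylcyclohex-2-ene-1-carboxylate | COC(=O)[C@@H]1C(C)=C[C@@H](O[Si](C)(C)C(C)(C)C)CC1(C)C | intermediate
9 | (1S,4S)-4-[(tert-butyldimethylsilyl)oxy]-2,6,6-trimethylcyclohex-2-ene-1-carbaldehyde | O=C[C@@H]1C(C)=C[C@@H](O[Si](C)(C)C(C)(C)C)CC1(C)C | intermediate
10 | (3E)-4-[(1S,4S)-4-[(tert-butyldimethylsilyl)oxy]-2,6,6-trimethylcyclohex-2-en-1-yl]but-3-en-2-one | CC(=O)/C=C/[C@@H]1C(C)=C[C@@H](O[Si](C)(C)C(C)(C)C)CC1(C)C | intermediate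
11 | (1E)-1-[(1S,4S)-4-[(tert-butyldimethylsilyl)oxy]-2,6,6-trimethylcyclohex-2-en-1-yl]-3-methylpenta-1,4-dien-3-ol (both carbinol epimers) | C=CC(C)(O)/C=C/[C@@H]1C(C)=C[C@@H](O[Si](C)(C)C(C)(C)C)CC1(C)C | intermediate
12 | [(2E,4E)-5-[(1S,4S)-4-[(tert-butyldimethylsilyl)oxy]-2,6,6-trimethylcyclohex-2-en-1-yl]-3-methylpenta-2,4-dien-1-yl]triphenylphosphonium bromide | [Br-].c1ccccc1[P+](c1ccccc1)(c1ccccc1)C/C=C(C)/C=C/[C@@H]1C(C)=C[C@@H](O[Si](C)(C)C(C)(C)C)CC1(C)C | intermediate
13 | (S)-α-ionone, (3E)-4-[(1S)-2,6,6-trimethylcyclohex-2-en-1-yl]but-3-en-2-one | CC(=O)/C=C/[C@@H]1C(C)=CCCC1(C)C | starting material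
14 | (1E)-3-methyl-1-[(1S)-2,6,6-trimethylcyclohex-2-en-1-yl]penta-1,4-dien-3-ol (both carbinol epimers) | C=CC(C)(O)/C=C/[C@@H]1C(C)=CCCC1(C)C | intermediate
15 | [(2E,4E)-3-methyl-5-[(1S)-2,6,6-trimethylcyclohex-2-en-1-yl]penta-2,4-dien-1-yl]triphenylphosphonium bromide | [Br-].c1ccccc1[P+](c1ccccc1)(c1ccccc1)C/C=C(C)/C=C/[C@@H]1C(C)=CCCC1(C)C | intermediate
16 | (2E,4E,6E)-2,7-dimethylocta-2,4,6-trienedial | O=C/C(C)=C/C=C/C=C(C)/C=O | starting material
17 | ylide of 15, [(2E,4E)-3-methyl-5-[(1S)-2,6,6-trimethylcyclohex-2-en-1-yl]penta-2,4-dien-1-ylidene]triphenylphosphorane | c1ccccc1P(c1ccccc1)(c1ccccc1)=C/C=C(C)/C=C/[C@@H]1C(C)=CCCC1(C)C | intermediate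
18 | (6S)-12′-apo-ε-caroten-12′-al | CC1=CCCC(C)(C)[C@@H]1/C=C/C(C)=C/C=C/C(C)=C/C=C/C=C(C)/C=O | intermediate
19 | ylide of 12, [(2E,4E)-5-[(1S,4S)-4-[(tert-butyldimethylsilyl)oxy]-2,6,6-trimethylcyclohex-2-en-1-yl]-3-methylpenta-2,4-dien-1-ylidene]triphenylphosphorane | c1ccccc1P(c1ccccc1)(c1ccccc1)=C/C=C(C)/C=C/[C@@H]1C(C)=C[C@@H](O[Si](C)(C)C(C)(C)C)CC1(C)C | intermediate
20 | (3S,6S,6′S)-3-[(tert-butyldimethylsilyl)oxy]-ε,ε-carotene | CC1=CCCC(C)(C)[C@@H]1/C=C/C(C)=C/C=C/C(C)=C/C=C/C=C(C)/C=C/C=C(C)/C=C/[C@@H]1C(C)=C[C@@H](O[Si](C)(C)C(C)(C)C)CC1(C)C | intermediate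
21 | (3S,6S,6′S)-ε,ε-caroten-3-ol | CC1=CCCC(C)(C)[C@@H]1/C=C/C(C)=C/C=C/C(C)=C/C=C/C=C(C)/C=C/C=C(C)/C=C/[C@@H]1C(C)=C[C@@H](O)CC1(C)C | target

Total step count: 13. Longest linear sequence: 10 steps (steps 1 to 8, 12 and 13).

Steps most likely to fail

Step 1. The annulation may stall after the conjugate addition: the acidic C6–H of the acyclic adduct can quench the system as a stabilised glutaconate-type anion whose ester is a poor acyl acceptor, so the Dieckmann closure may not take place, and double Michael addition may compete. The fallback sets out from 1, comes back at 5, and still makes both bonds in one operation, but under Lewis-acidic conditions where no proton transfer can disarm the second nucleophile. Compound 1 is converted with LiN(iPr)2 and Me3SiCl (THF, −78 °C) into the bis(silyl ketene acetal) 1,5-dimethoxy-3,3-dimethyl-1,5-bis(trimethylsilyloxy)penta-1,4-diene F1. But-2-ynoic acid is turned with oxalyl chloride into but-2-ynoyl chloride F2. F1 and F2 are combined in CH2Cl2 at −78 °C in the presence of TiCl4. C-acylation of one ketene acetal (C2–C3) and 6-endo-dig Mukaiyama–Michael closure of the other onto the chelated ynone (C5–C6) should give 5 after aqueous work-up.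

Step 3. The catalyst may discriminate poorly between the alkenyl and the CH2–C(CH3)2 flanks of the carbonyl, so that enantiomer selection in the kinetic resolution is weak or of the opposite sense. The fallback sets out from 6 and comes back at 7, and separates diastereoselection from enantioselection. Luche reduction of 6 (NaBH4, CeCl3·7H2O, MeOH, −78 °C) should give, under substrate control, racemic methyl trans-4-hydroxy-2,6,6-trimethylcyclohex-2-ene-1-carboxylate F3. Acylation with Burkholderia cepacia lipase and vinyl acetate in tert-butyl methyl ether should, by the empirical rule for secondary alcohols with the gem-dimethyl flank as the large group, convert the (1S,4S)-enantiomer into methyl (1S,4S)-4-acetoxy-2,6,6-trimethylcyclohex-2-ene-1-carboxylate F4. F4 is separated from the unreacted (1R,4R)-alcohol and hydrolysed with the same lipase in pH 7 buffer to 7.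

Step 2. Over-reaction may remove the vinylogously activated ester on C6 as well, or only demethylate it. The fallback sets out from 5 and comes back at 6, and replaces halide-mediated dealkoxycarbonylation by hydrolysis and re-esterification. Heating 5 in 6 M HCl/AcOH at 80 °C hydrolyses both esters; the β-keto acid loses CO2 at once while the vinylogous acid should persist, giving 2,6,6-trimethyl-4-oxocyclohex-2-ene-1-carboxylic acid F5. F5 is re-esterified with Me3SiCHN2 in MeOH/toluene to 6.

Further compounds
F1 | step 1 | 1,5-dimethoxy-3,3-dimethyl-1,5-bis(trimethylsilyloxy)penta-1,4-diene | COC(O[Si](C)(C)C)=CC(C)(C)C=C(OC)O[Si](C)(C)C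
F2 | step 1 | but-2-ynoyl chloride | CC#CC(Cl)=O
F3 | step 3 | racemic methyl trans-4-hydroxy-2,6,6-trimethylcyclohex-2-ene-1-carboxylate [(1S,4S) and (1R,4R)] | COC(=O)[C@@H]1C(C)=C[C@@H](O)CC1(C)C.COC(=O)[C@H]1C(C)=C[C@H](O)CC1(C)C
F4 | step 3 | methyl (1S,4S)-4-acetoxy-2,6,6-trimethylcyclohex-2-ene-1-carboxylate | COC(=O)[C@@H]1C(C)=C[C@@H](OC(C)=O)CC1(C)C
F5 | step 2 | 2,6,6-trimethyl-4-oxocyclohex-2-ene-1-carboxylic acid | OC(=O)C1C(C)=CC(=O)CC1(C)C
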